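**Retrosynthetic overview**

1. Last step: hydrogenolysis of the tetradeca-O-benzyl ether of epicatechin-(4β→8)-epifisetinidol-(4β→8)-catechin (units U, M and L from top to bottom; rings A/B/C in each unit).
2. Key disconnection: the pyran rings C(U) and C(M) are both opened at C4–C4a, which leaves an open-chain bis-carbinol whose only heterocycle is ring C(L); one acid-triggered double Friedel–Crafts cascade closes both rings. Enabling feature: each C4 is bonded to C8 of the next unit, an arene carbon flanked by C7–O and C8a–O1, so a C4 carbinol ionises to a 2,6-dioxygenated benzylic cation, while C4a of the aryl ether tethered through O1–C2–C3 is ortho/para to the ring-A oxygens.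
3. The bis-carbinol comes from two aryllithium–aldehyde additions in which a bromine fixes each 4→8 junction: C8(L)–Li (from 8-bromocatechin) adds to the unit-M aldehyde, then C8(M)–Li adds to the unit-U aldehyde.
4. Both α-benzyloxy-β-aryloxy aldehydes derive from one Evans syn-glycolate aldol adduct (C2/C3 of U and M) by copper-catalysed O-arylation with retention.
5. Ring order: ring C(L) is bought with (+)-catechin; rings C(M) and C(U) are formed together in the key step.

Key step: step 17

Remark: flavan numbering with the unit suffixes U, M and L is also used for open-chain intermediates; 1,3-bis(benzyloxy)-5-iodobenzene is taken as a catalogue compound (otherwise it follows from dibenzylation of 5-iodoresorcinol).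

**Route**

Step 1
Reactants: 1 (+)-catechin
Product: 2 5,7,3',4'-tetra-O-benzyl-(+)-catechin
Conditions: BnBr, K2CO3, DMF, 0 °C to rt
Reagents that add atoms: benzyl bromide, BrCc1ccccc1
Why: Williamson etherification of the four phenols under carbonate leaves the less acidic C3 alcohol free and does not touch C2 or C3.

Step 2
Reactants: 2 5,7,3',4'-tetra-O-benzyl-(+)-catechin
Product: 3 3,5,7,3',4'-penta-O-benzyl-(+)-catechin
Conditions: NaH, BnBr, DMF, 0 °C to rt
Reagents that add atoms: benzyl bromide, BrCc1ccccc1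
Why: Williamson etherification of the secondary alcohol removes the last acidic proton before organolithium chemistry.

Step 3
Reactants: 3 3,5,7,3',4'-penta-O-benzyl-(+)-catechin
Product: 4 8-bromo-3,5,7,3',4'-penta-O-benzyl-(+)-catechin
Conditions: NBS, CH2Cl2, −78 °C to 0 °C
Reagents that add atoms: N-bromosuccinimide, O=C1CCC(=O)N1Br
Why: electrophilic aromatic bromination of 5,7-di-O-benzylflavan-3-ols goes to C8, which places the halogen at the future interflavan carbon.

Step 4
Reactants: 5 (S)-4-benzyloxazolidin-2-one; 6 benzyloxyacetyl chloride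
Product: 8 (S)-4-benzyl-3-[2-(benzyloxy)acetyl]oxazolidin-2-one, via lithium oxazolidinide 7 (not isolated)
Conditions: n-BuLi, THF, −78 °C; then 6, −78 to 0 °C
Reagents that add atoms: none
Why: N-acylation of the lithiated auxiliary with an acid chloride is the standard entry to Evans glycolate imides.

Step 5
Reactants: 8 (S)-4-benzyl-3-[2-(benzyloxy)acetyl]oxazolidin-2-one; 9 3,4-bis(benzyloxy)benzaldehyde
Product: 11 (S)-4-benzyl-3-[(2S,3R)-2-(benzyloxy)-3-[3,4-bis(benzyloxy)phenyl]-3-hydroxypropanoyl]oxazolidin-2-one, via Z-boron enolate 10 (not isolated)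
Conditions: Bu2BOTf, Et3N, CH2Cl2, −78 to 0 °C; then 9, −78 to 0 °C; pH 7 buffer, MeOH, H2O2
Reagents that add atoms: none
Why: Evans syn-aldol reaction through the Z-boron enolate and a Zimmerman–Traxler chair, in which the (S)-benzyl auxiliary sets the benzylic carbinol (future C2, R) and the benzyloxy carbon (future C3) in the syn relationship that maps onto 2,3-cis.

Step 6
Reactants: 11 syn-aldol adduct
Product: 12 (1R,2R)-2-(benzyloxy)-1-[3,4-bis(benzyloxy)phenyl]propane-1,3-diol
Conditions: LiBH4, MeOH (1 equiv), THF, 0 °C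
Reagents that add atoms: none
Why: reductive cleavage of the N-acyloxazolidinone gives the primary alcohol and the recoverable auxiliary without touching either stereocenter.

Step 7
Reactants: 12 diol
Product: 13 (1R,2R)-2-(benzyloxy)-1-[3,4-bis(benzyloxy)phenyl]-3-[(tert-butyldiphenylsilyl)oxy]propan-1-ol
Conditions: TBDPSCl, imidazole, CH2Cl2, 0 °C
Reagents that add atoms: tert-butylchlorodiphenylsilane, CC(C)(C)[Si](Cl)(c1ccccc1)c1ccccc1
Why: silylation with a bulky chlorosilane selects the primary hydroxyl over the hindered secondary benzylic one.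

Step 8
Reactants: 13 silyl ether alcohol; 14 1,3-bis(benzyloxy)-5-iodobenzene
Product: 15 tert-butyl{[(2R,3R)-2-(benzyloxy)-3-[3,5-bis(benzyloxy)phenoxy]-3-[3,4-bis(benzyloxy)phenyl]propyl]oxy}diphenylsilane
Conditions: CuI (20 mol%), 3,4,7,8-tetramethyl-1,10-phenanthroline (40 mol%), Cs2CO3, 4 Å MS, toluene, 100 °C
Reagents that add atoms: none
Why: Ullmann-type copper-catalysed C–O coupling of a secondary alcohol with an aryl iodide forms the aryl–oxygen bond and never breaks the carbinol C–O bond, so the electron-rich benzylic stereocenter is retained where an SN2 or Mitsunobu etherification would risk ionisation.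

Step 9
Reactants: 15 silyl ether
Product: 16 (2R,3R)-2-(benzyloxy)-3-[3,5-bis(benzyloxy)phenoxy]-3-[3,4-bis(benzyloxy)phenyl]propan-1-ol
Conditions: Bu4NF, AcOH, THF, 0 °C to rt
Reagents that add atoms: none
Why: fluoride-mediated desilylation under buffered conditions leaves benzyl ethers and the benzylic aryl ether untouched.

Step 10
Reactants: 16 primary alcohol
Product: 17 (2S,3R)-2-(benzyloxy)-3-[3,5-bis(benzyloxy)phenoxy]-3-[3,4-bis(benzyloxy)phenyl]propanal (unit-U aldehyde)
Conditions: Dess–Martin periodinane, NaHCO3, CH2Cl2, 0 °C to rt; used at once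
Reagents that add atoms: none
Why: Dess–Martin oxidation under buffered, non-basic conditions should deliver the epimerisable α-benzyloxy aldehyde without loss of configuration at C3.

Step 11
Reactants: 18 2-bromo-1-fluoro-3-iodobenzene
Product: 19 1-(benzyloxy)-2-bromo-3-iodobenzene
Conditions: BnOH, NaH, DMF, 0 to 70 °C
Reagents that add atoms: benzyl alcohol, OCc1ccccc1
Why: nucleophilic aromatic substitution displaces fluoride, the best SNAr leaving group and activated by the ortho bromine, to give an arene with an iodide for coupling beside a bromide kept for lithiation.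

Step 12
Reactants: 13 silyl ether alcohol; 19 1-(benzyloxy)-2-bromo-3-iodobenzene
Product: 20 tert-butyl{[(2R,3R)-2-(benzyloxy)-3-[3-(benzyloxy)-2-bromophenoxy]-3-[3,4-bis(benzyloxy)phenyl]propyl]oxy}diphenylsilane
Conditions: CuI (20 mol%), 3,4,7,8-tetramethyl-1,10-phenanthroline (40 mol%), Cs2CO3, 4 Å MS, toluene, 90 °C
Reagents that add atoms: none
Why: Ullmann-type C–O coupling is chemoselective for the carbon–iodine bond over the doubly flanked carbon–bromine bond and retains the benzylic carbinol configuration.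

Step 13
Reactants: 20 silyl ether
Product: 21 (2R,3R)-2-(benzyloxy)-3-[3-(benzyloxy)-2-bromophenoxy]-3-[3,4-bis(benzyloxy)phenyl]propan-1-ol
Conditions: Bu4NF, AcOH, THF, 0 °C to rt
Reagents that add atoms: none
Why: buffered fluoride desilylation frees the primary alcohol without affecting the aryl bromide or the ethers.

Step 14
Reactants: 21 primary alcohol
Product: 22 (2S,3R)-2-(benzyloxy)-3-[3-(benzyloxy)-2-bromophenoxy]-3-[3,4-bis(benzyloxy)phenyl]propanal (unit-M aldehyde)
Conditions: Dess–Martin periodinane, NaHCO3, CH2Cl2, 0 °C to rt; used at once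
Reagents that add atoms: none
Why: Dess–Martin oxidation under buffered conditions should give the α-benzyloxy aldehyde without epimerisation.

Step 15
Reactants: 4 8-bromo-penta-O-benzylcatechin; 22 unit-M aldehyde
Product: 24 C4(M)-O-triethylsilyl carbinol joining C8(L) to the open unit-M chain (both C4(M) epimers), via 8-lithiocatechin ether 23 (not isolated)
Conditions: t-BuLi (2 equiv), THF, −78 °C; then 22, −78 °C; then Et3SiCl, −78 to 0 °C
Reagents that add atoms: chlorotriethylsilane, CC[Si](Cl)(CC)CC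
Why: bromine–lithium exchange and 1,2-addition of the aryllithium to the aldehyde make the C4(M)–C8(L) bond at the carbon defined by the halogen, and in situ silylation installs a base-stable, ionisable leaving group; the carbinol epimer mixture is irrelevant because this centre is erased on ionisation.

Step 16
Reactants: 24 silyl carbinol bromide; 17 unit-U aldehyde
Product: 26 open-chain bis-carbinol (C4(M)–OSiEt3, C4(U)–OH; epimer mixture at both carbinol carbons), via ring-A(M) aryllithium 25 (not isolated)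
Conditions: t-BuLi (2 equiv), THF, −78 °C; then 17, −78 °C; pH 7 buffer
Reagents that add atoms: none
Why: bromine–lithium exchange followed by aldehyde addition forms the C4(U)–C8(M) bond at the carbon between O7 and O1 of the 5-deoxy ring, a position that electrophilic substitution (which prefers C6) would not select.

Step 17
Reactants: 26 open-chain bis-carbinol
Product: 28 tetradeca-O-benzyl epicatechin-(4β→8)-epifisetinidol-(4β→8)-catechin, via ring-C(M)-closed carbinol 27 (not isolated)
Conditions: TMSOTf (0.3 equiv), 4 Å MS, CH2Cl2 (0.005 M), −78 to −30 °C; Et3N quench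
Reagents that add atoms: none
Why: TMSOTf ionises the C4(M)–OSiEt3 and C4(U)–OH groups to 2,6-dioxygenated benzylic cations (ortho-quinone-methide oxocarbenium ions of rings A(L) and A(M)), and each cation is captured by the aryl ether carbon held six atoms away, C4a(M) (ortho to O1, para to O7) and then C4a(U) (ortho to O1, ortho/para to O5 and O7), with rearomatisation returning the acid. The closest known reaction type is the acid-catalysed intramolecular Friedel–Crafts cycloalkylation of 3-aryloxy-1-arylpropan-1-ols to 4-arylchromans, run here twice in one flask, and it is kin to the flavan-4-yl cation arylations used for interflavan bonds. Rings C(M) and C(U) each close in a six-membered mode that is 6-exo-trig at the cationic carbon and endo with respect to the arene, while the competing five-membered closures onto the catechol rings B are disfavoured by their far lower nucleophilicity. Each new stereocenter (C4(M), C4(U)) is set by allylic 1,3-strain: the two ortho oxygens of the cation-bearing arene force C3–H into the cation plane, the tether through C2 delivers the arene to the face that carries C2, and that face is anti to the C3 benzyloxy group, which should give the 3,4-trans (4β) relationship whatever the carbinol configuration was. The step needs regioselectivity at both arenes and suppression of intermolecular alkylation; the first is secured because ring A(M) has only one free position ortho to O1 (C8 carries the other chain) and ring A(U) is symmetric, the second by high dilution.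

Step 18
Reactants: 28 tetradeca-O-benzyl trimer
Product: 29 CNP0270097.1, epicatechin-(4β→8)-epifisetinidol-(4β→8)-catechin
Conditions: H2 (1 atm), Pd(OH)2/C, THF/MeOH/H2O, rt
Reagents that add atoms: none
Why: catalytic hydrogenolysis removes all fourteen benzyl ethers, while the diarylmethine C–C bonds and the stereocenters are not affected.

**Compound list**

1 | (+)-catechin, (2R,3S)-2-(3,4-dihydroxyphenyl)chromane-3,5,7-triol | Oc1cc(O)c2c(c1)O[C@H](c1ccc(O)c(O)c1)[C@@H](O)C2 | starting material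
2 | 5,7,3',4'-tetra-O-benzyl-(+)-catechin (2R,3S; 3-OH free) | C(c3ccccc3)Oc1cc(OCc3ccccc3)c2c(c1)O[C@H](c1ccc(OCc3ccccc3)c(OCc3ccccc3)c1)[C@@H](O)C2 | intermediate
3 | 3,5,7,3',4'-penta-O-benzyl-(+)-catechin (2R,3S) | C(c3ccccc3)Oc1cc(OCc3ccccc3)c2c(c1)O[C@H](c1ccc(OCc3ccccc3)c(OCc3ccccc3)c1)[C@@H](OCc1ccccc1)C2 | intermediate
4 | 8-bromo-3,5,7,3',4'-penta-O-benzyl-(+)-catechin (2R,3S) | Brc1c(OCc3ccccc3)cc(OCc3ccccc3)c2c1O[C@H](c1ccc(OCc3ccccc3)c(OCc3ccccc3)c1)[C@@H](OCc1ccccc1)C2 | intermediate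
5 | (S)-4-benzyloxazolidin-2-one | O=C1OC[C@H](Cc2ccccc2)N1 | starting material
6 | benzyloxyacetyl chloride | O=C(Cl)COCc1ccccc1 | starting material
7 | lithium (S)-4-benzyl-2-oxooxazolidin-3-ide | O=C1OC[C@H](Cc2ccccc2)N1[Li] | intermediate (not isolated)
8 | (S)-4-benzyl-3-[2-(benzyloxy)acetyl]oxazolidin-2-one | O=C1OC[C@H](Cc2ccccc2)N1C(=O)COCc1ccccc1 | intermediate
9 | 3,4-bis(benzyloxy)benzaldehyde | O=Cc1ccc(OCc2ccccc2)c(OCc2ccccc2)c1 | starting material
10 | (Z)-dibutylboron enolate of 8 (enolate O–B and benzyloxy cis) | O=C1OC[C@H](Cc2ccccc2)N1/C(OB(CCCC)CCCC)=C/OCc1ccccc1 | intermediate (not isolated)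
11 | (S)-4-benzyl-3-[(2S,3R)-2-(benzyloxy)-3-[3,4-bis(benzyloxy)phenyl]-3-hydroxypropanoyl]oxazolidin-2-one | O=C1OC[C@H](Cc2ccccc2)N1C(=O)[C@@H](OCc1ccccc1)[C@H](O)c1ccc(OCc2ccccc2)c(OCc2ccccc2)c1 | intermediate
12 | (1R,2R)-2-(benzyloxy)-1-[3,4-bis(benzyloxy)phenyl]propane-1,3-diol | OC[C@@H](OCc1ccccc1)[C@H](O)c1ccc(OCc2ccccc2)c(OCc2ccccc2)c1 | intermediate
13 | (1R,2R)-2-(benzyloxy)-1-[3,4-bis(benzyloxy)phenyl]-3-[(tert-butyldiphenylsilyl)oxy]propan-1-ol | CC(C)(C)[Si](OC[C@@H](OCc1ccccc1)[C@H](O)c1ccc(OCc2ccccc2)c(OCc2ccccc2)c1)(c1ccccc1)c1ccccc1 | intermediate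
14 | 1,3-bis(benzyloxy)-5-iodobenzene | Ic1cc(OCc2ccccc2)cc(OCc2ccccc2)c1 | starting material
15 | tert-butyl{[(2R,3R)-2-(benzyloxy)-3-[3,5-bis(benzyloxy)phenoxy]-3-[3,4-bis(benzyloxy)phenyl]propyl]oxy}diphenylsilane | CC(C)(C)[Si](OC[C@@H](OCc1ccccc1)[C@H](Oc1cc(OCc2ccccc2)cc(OCc2ccccc2)c1)c1ccc(OCc2ccccc2)c(OCc2ccccc2)c1)(c1ccccc1)c1ccccc1 | intermediate
16 | (2R,3R)-2-(benzyloxy)-3-[3,5-bis(benzyloxy)phenoxy]-3-[3,4-bis(benzyloxy)phenyl]propan-1-ol | OC[C@@H](OCc1ccccc1)[C@H](Oc1cc(OCc2ccccc2)cc(OCc2ccccc2)c1)c1ccc(OCc2ccccc2)c(OCc2ccccc2)c1 | intermediate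
17 | (2S,3R)-2-(benzyloxy)-3-[3,5-bis(benzyloxy)phenoxy]-3-[3,4-bis(benzyloxy)phenyl]propanal (unit-U aldehyde) | O=C[C@@H](OCc1ccccc1)[C@H](Oc1cc(OCc2ccccc2)cc(OCc2ccccc2)c1)c1ccc(OCc2ccccc2)c(OCc2ccccc2)c1 | intermediate
18 | 2-bromo-1-fluoro-3-iodobenzene | Fc1cccc(I)c1Br | starting material
19 | 1-(benzyloxy)-2-bromo-3-iodobenzene | Ic1cccc(OCc2ccccc2)c1Br | intermediate
20 | tert-butyl{[(2R,3R)-2-(benzyloxy)-3-[3-(benzyloxy)-2-bromophenoxy]-3-[3,4-bis(benzyloxy)phenyl]propyl]oxy}diphenylsilane | CC(C)(C)[Si](OC[C@@H](OCc1ccccc1)[C@H](Oc1cccc(OCc2ccccc2)c1Br)c1ccc(OCc2ccccc2)c(OCc2ccccc2)c1)(c1ccccc1)c1ccccc1 | intermediate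
21 | (2R,3R)-2-(benzyloxy)-3-[3-(benzyloxy)-2-bromophenoxy]-3-[3,4-bis(benzyloxy)phenyl]propan-1-ol | OC[C@@H](OCc1ccccc1)[C@H](Oc1cccc(OCc2ccccc2)c1Br)c1ccc(OCc2ccccc2)c(OCc2ccccc2)c1 | intermediate
22 | (2S,3R)-2-(benzyloxy)-3-[3-(benzyloxy)-2-bromophenoxy]-3-[3,4-bis(benzyloxy)phenyl]propanal (unit-M aldehyde) | O=C[C@@H](OCc1ccccc1)[C@H](Oc1cccc(OCc2ccccc2)c1Br)c1ccc(OCc2ccccc2)c(OCc2ccccc2)c1 | intermediate
23 | 8-lithio-3,5,7,3',4'-penta-O-benzyl-(+)-catechin | [Li]c1c(OCc3ccccc3)cc(OCc3ccccc3)c2c1O[C@H](c1ccc(OCc3ccccc3)c(OCc3ccccc3)c1)[C@@H](OCc1ccccc1)C2 | intermediate (not isolated)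
24 | penta-O-benzylcatechin carrying at C8 the 1-(triethylsilyloxy)propyl chain of 22 (2-benzyloxy, 3-(3-benzyloxy-2-bromophenoxy), 3-[3,4-bis(benzyloxy)phenyl]; chain C2 and C3 as in 22, carbinol carbon as both epimers) | CC[Si](CC)(CC)OC(c1c(OCc3ccccc3)cc(OCc3ccccc3)c2c1O[C@H](c1ccc(OCc3ccccc3)c(OCc3ccccc3)c1)[C@@H](OCc1ccccc1)C2)[C@@H](OCc1ccccc1)[C@H](Oc1cccc(OCc2ccccc2)c1Br)c1ccc(OCc2ccccc2)c(OCc2ccccc2)c1 | intermediate
25 | aryllithium from 24 (lithium in place of bromine on ring A(M)) | CC[Si](CC)(CC)OC(c1c(OCc3ccccc3)cc(OCc3ccccc3)c2c1O[C@H](c1ccc(OCc3ccccc3)c(OCc3ccccc3)c1)[C@@H](OCc1ccccc1)C2)[C@@H](OCc1ccccc1)[C@H](Oc1cccc(OCc2ccccc2)c1[Li])c1ccc(OCc2ccccc2)c(OCc2ccccc2)c1 | intermediate (not isolated)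
26 | open-chain bis-carbinol: 24 in which the bromine is replaced by the 1-hydroxypropyl chain of 17 (2-benzyloxy, 3-[3,5-bis(benzyloxy)phenoxy], 3-[3,4-bis(benzyloxy)phenyl]; chain C2 and C3 as in 17 and 22, both carbinol carbons as epimer mixtures) | CC[Si](CC)(CC)OC(c1c(OCc3ccccc3)cc(OCc3ccccc3)c2c1O[C@H](c1ccc(OCc3ccccc3)c(OCc3ccccc3)c1)[C@@H](OCc1ccccc1)C2)[C@@H](OCc1ccccc1)[C@H](Oc1cccc(OCc2ccccc2)c1C(O)[C@@H](OCc1ccccc1)[C@H](Oc1cc(OCc2ccccc2)cc(OCc2ccccc2)c1)c1ccc(OCc2ccccc2)c(OCc2ccccc2)c1)c1ccc(OCc2ccccc2)c(OCc2ccccc2)c1 | intermediate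
27 | nona-O-benzyl epifisetinidol-(4β→8)-catechin carrying at C8(M) the open 1-hydroxypropyl chain of unit U (ring C(M) closed, ring C(U) open; carbinol epimers) | OC([C@@H](OCc1ccccc1)[C@H](Oc1cc(OCc2ccccc2)cc(OCc2ccccc2)c1)c1ccc(OCc2ccccc2)c(OCc2ccccc2)c1)c1c(OCc3ccccc3)ccc2c1O[C@H](c1ccc(OCc3ccccc3)c(OCc3ccccc3)c1)[C@H](OCc1ccccc1)[C@H]2c1c(OCc3ccccc3)cc(OCc3ccccc3)c2c1O[C@H](c1ccc(OCc3ccccc3)c(OCc3ccccc3)c1)[C@@H](OCc1ccccc1)C2 | intermediate (not isolated)
28 | tetradeca-O-benzyl epicatechin-(4β→8)-epifisetinidol-(4β→8)-catechin (U: 2R,3R,4R; M: 2R,3R,4R; L: 2R,3S) | C(c3ccccc3)Oc1cc(OCc3ccccc3)c2c(c1)O[C@H](c1ccc(OCc3ccccc3)c(OCc3ccccc3)c1)[C@H](OCc1ccccc1)[C@H]2c1c(OCc3ccccc3)ccc2c1O[C@H](c1ccc(OCc3ccccc3)c(OCc3ccccc3)c1)[C@H](OCc1ccccc1)[C@H]2c1c(OCc3ccccc3)cc(OCc3ccccc3)c2c1O[C@H](c1ccc(OCc3ccccc3)c(OCc3ccccc3)c1)[C@@H](OCc1ccccc1)C2 | intermediate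
29 | CNP0270097.1, epicatechin-(4β→8)-epifisetinidol-(4β→8)-catechin | Oc1cc(O)c2c(c1)O[C@H](c1ccc(O)c(O)c1)[C@H](O)[C@H]2c1c(O)ccc2c1O[C@H](c1ccc(O)c(O)c1)[C@H](O)[C@H]2c1c(O)cc(O)c2c1O[C@H](c1ccc(O)c(O)c1)[C@@H](O)C2 | target

**Step count and risks**

Total steps: 18. Longest linear sequence: 11 steps (steps 4–7, then 12–18).

Steps most likely to fail:

Step 17. The two ionisations may not stay in step: loss of the C3 proton or a 1,2-hydride shift from an open-chain cation, intermolecular alkylation, or a stalled second closure while ring A(M) is deactivated by the cation it carries would erode the cascade. Fallback: the rings are closed one at a time. Setting out from 24, catalytic TMSOTf in CH2Cl2 at −78 °C should close ring C(M) alone to the ring-closed dimer bromide F1, a compact substrate free of the acid-labile silyl ether. Bromine–lithium exchange on F1 (t-BuLi, THF, −78 °C) and addition to 17 then gives 27, which is now isolated. It comes back to the route at 27, whose single remaining closure under the conditions of step 17 gives 28.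

Step 12. Copper–oxygen bond formation at an iodide flanked by bromine may be too slow for a hindered, α-branched secondary alkoxide, with reduction of the iodide or coupling at the carbon–bromine bond taking over. Fallback: the arene is activated for uncatalysed substitution instead. Setting out from 13, the potassium alkoxide (KN(SiMe3)2, THF, −40 °C) is treated with 1-(benzyloxy)-3-fluoro-2-nitrobenzene F2 (from 1,3-difluoro-2-nitrobenzene, benzyl alcohol and K2CO3 in DMF) in an SNAr reaction that again leaves the carbinol C–O bond intact and should give the nitro ether F3. Reduction with Fe and NH4Cl in EtOH/H2O gives the aniline F4, and Sandmeyer bromination (t-BuONO, CuBr2, MeCN, 0 °C to rt) comes back to the route at 20.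

Step 8. Turnover of the copper alkoxide of the hindered benzylic alcohol may be poor, and the alkoxide may be oxidised to the aryl ketone. Fallback: the ether is made by inversion instead of retention. Setting out from 13, Dess–Martin oxidation gives the aryl ketone F5. Chelation-controlled reduction with Zn(BH4)2 in Et2O at −20 °C should give the anti alcohol F6, the C1 epimer of 13. Mitsunobu etherification of F6 with 3,5-bis(benzyloxy)phenol (PPh3, diisopropyl azodicarboxylate, toluene, 0 °C) inverts the benzylic carbon and comes back to the route at 15.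

Further compounds

F1 | step 17 | 8-bromo-nona-O-benzyl epifisetinidol-(4β→8)-catechin (bromine on C8 of unit M; M: 2R,3R,4R; L: 2R,3S) | Brc1c(OCc3ccccc3)ccc2c1O[C@H](c1ccc(OCc3ccccc3)c(OCc3ccccc3)c1)[C@H](OCc1ccccc1)[C@H]2c1c(OCc3ccccc3)cc(OCc3ccccc3)c2c1O[C@H](c1ccc(OCc3ccccc3)c(OCc3ccccc3)c1)[C@@H](OCc1ccccc1)C2
F2 | step 12 | 1-(benzyloxy)-3-fluoro-2-nitrobenzene | [O-][N+](=O)c1c(F)cccc1OCc1ccccc1
F3 | step 12 | tert-butyl{[(2R,3R)-2-(benzyloxy)-3-[3-(benzyloxy)-2-nitrophenoxy]-3-[3,4-bis(benzyloxy)phenyl]propyl]oxy}diphenylsilane | CC(C)(C)[Si](OC[C@@H](OCc1ccccc1)[C@H](Oc1cccc(OCc2ccccc2)c1[N+](=O)[O-])c1ccc(OCc2ccccc2)c(OCc2ccccc2)c1)(c1ccccc1)c1ccccc1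
F4 | step 12 | 2-amino analogue of 20 (NH2 in place of bromine; chain 2R,3R) | CC(C)(C)[Si](OC[C@@H](OCc1ccccc1)[C@H](Oc1cccc(OCc2ccccc2)c1N)c1ccc(OCc2ccccc2)c(OCc2ccccc2)c1)(c1ccccc1)c1ccccc1
F5 | step 8 | (R)-2-(benzyloxy)-1-[3,4-bis(benzyloxy)phenyl]-3-[(tert-butyldiphenylsilyl)oxy]propan-1-one | CC(C)(C)[Si](OC[C@@H](OCc1ccccc1)C(=O)c1ccc(OCc2ccccc2)c(OCc2ccccc2)c1)(c1ccccc1)c1ccccc1
F6 | step 8 | (1S,2R)-2-(benzyloxy)-1-[3,4-bis(benzyloxy)phenyl]-3-[(tert-butyldiphenylsilyl)oxy]propan-1-ol | CC(C)(C)[Si](OC[C@@H](OCc1ccccc1)[C@@H](O)c1ccc(OCc2ccccc2)c(OCc2ccccc2)c1)(c1ccccc1)c1ccccc1
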